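## Structural features

The target (36) is a linear C15 chain in which an ether oxygen links C7 and C13 into an eight-membered oxocene (O, C7–C13); the ring contains a C9=C10 double bond that is cis within the ring and carries chlorine on C10. On the ring, the ethyl group at C13 and the side chain at C7 are cis across the oxygen, and the bromine at C12 is trans to the neighbouring ethyl group. The side chain continues the array: C7, the C6 carbinol and the C5 chloride are contiguous and mutually syn, and C5 is bonded to a (Z)-C3=C4 alkene that ends in the C1≡C2 terminal alkyne. The five stereocentres therefore form two contiguous groups, C12/C13 and C5/C6/C7, which meet at the ring oxygen. The fragile groups are: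
- the secondary bromide β to the ether oxygen (elimination, oxonium participation);
- the C5 chloride, which is allylic and part of a chlorohydrin (epoxide closure under base);
- the (Z)-enyne (isomerisation, sensitivity to base);
- the trisubstituted chloroalkene (reductive metal conditions).

The main difficulty is the medium ring with chlorine regiodefined on C10 and the 2,8-cis relationship: direct eight-membered closure is slow, and a vinyl chloride is a poor partner in most ring-forming alkene chemistry. A second difficulty is C6, whose configuration runs against the inherent facial preference of an α-alkoxy aldehyde. The key step exploits the fact that C10 is a single chlorine-bearing carbon between C9 and C11. Removing it leaves a seven-membered oxepene (O, C7, C8, C9, C11, C12, C13) with a C9=C11 enol ether, which closes easily and can accept a CCl unit.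

## Logic of the disconnections

36 ⇒ 35. The C1–Si bond is the last one made to disappear. The alkyne terminus is carried as a silylalkyne so that the enyne can be attached by metathesis. The forward step must remove silicon without closing the C5/C6 chlorohydrin to an epoxide or eliminating HBr.

35 ⇒ 31 + 34 (and 34 ⇒ 32 + 33). The C3=C4 bond is cut. This removes the whole enyne from the sensitive chlorohydrin and leaves a plain vinyl group on C5, so no aldehyde is ever needed at C4 next to the epimerisable C5 chloride. The demand is Z selectivity in a cross-metathesis and inertness of the ring chloroalkene. 34 comes from 32 and 33 in one coupling.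

31 ⇒ 28 + 29. The C5–C6 bond is cut. Both side-chain stereocentres and the C5 chloride arrive in one step from an aldehyde at C6 and a three-carbon chloroallyl unit. The demand is reagent control strong enough to override the α-alkoxy aldehyde and a closed transition state that gives the 5,6-syn chlorohydrin.

28 ⇒ 27 ⇒ 26. Only the oxidation level and the protecting group at C6 change. C6 is carried as a silyl ether rather than as a benzylic ether, because a benzylic ether would not survive the Lewis acid that later unmasks the C12 oxygen. This ordering is what lets the bromide be installed while C6 is still masked. The forward steps must be non-basic because the bromide is already present.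

26 ⇒ 25 ⇒ 24. The C12–Br bond is traced back to a C12–O bond of opposite configuration. The C12 oxygen cis to the ethyl group is what a syn-selective allylboration delivers, and one SN2 inversion then gives the trans bromide. Bromination is placed before the side chain is built, so that no second free hydroxyl (C6) competes. The demand is clean inversion at a hindered ring carbon.

24 ⇒ 23 ⇒ 21. The C9–H bond is traced back to a C9–O bond of an enol triflate, and the triflate to the C9 enolate made by hydride addition to C11 of an enone. This moves the double bond from C10=C11 to C9=C10 without ambiguity, because the enolate is generated regiospecifically. The demand is 1,4- rather than 1,2-hydride addition, and palladium insertion into C–OTf rather than C–Cl.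

21 ⇒ 18 + 19 (key disconnection). The C9–C10 and C10–C11 bonds are cut and the CCl carbon is removed. The eight-membered chloroenone becomes a seven-membered silyl enol ether plus a one-carbon carbene source. The medium-ring problem is thereby replaced by a normal-ring problem. The forward step needs chemoselective carbene addition to the enol ether and a ring opening that does not trigger β-elimination of the ring oxygen.

18 ⇒ 17 ⇒ 15 ⇒ 14. The C9=C11 bond is cut (ring-closing metathesis), then the enol ether is traced to a methyl ketone and the ketone to a terminal alkyne. Cyclisation to a seven-membered ring with an oxygen in the tether is favourable. The demand is kinetic enolisation at the methyl group, since enolisation toward C8 would expel the C7 alkoxide.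

14 ⇒ 13 ⇒ 12 ⇒ 9 + 10. After protecting-group and oxidation-level changes at C6, the C7–C8 bond is cut. C7 becomes the α-carbon of a glycolate imide and C8–C10 a propargyl electrophile. The auxiliary has to set C7 independently of the existing C12/C13 centres, which later makes the 2,8-cis relationship a consequence of two reagent-controlled steps.

9 ⇒ 6 + 7 and 6 ⇒ 4 + 5. The imide C–N bond and the O–C7 ether bond are cut. This reduces the problem to a secondary alcohol, a two-carbon glycolate unit and a recoverable auxiliary. The demand is O-alkylation of a hindered secondary alkoxide.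

4 ⇒ 1 + 2. The C12–C13 bond is cut. Both ring stereocentres come from an achiral aldehyde and an achiral allyl ether under control of a chiral boron reagent. Syn selectivity requires a (Z)-alkoxyallyl reagent.

## Other disconnections considered

Alternative 1: The cut is C8–C9, with the C7–H bond made in the same operation. In the forward sense the acyclic enol ether A1 carries a 1,1-disubstituted C7=C8 enol ether and an (E)-2-chloro-1-iodoalkene terminus at C9. It would be hydroborated with 9-BBN (boron to C8, hydrogen to C7), and the resulting B-alkyl group coupled intramolecularly with the alkenyl iodide under PdCl2(dppf) and base to give oxocene A2.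

- In its favour: the chloroalkene is installed before cyclisation with position and geometry fixed, and the C–I bond reacts ahead of C–Cl. This is better than the chosen plan, which needs steps 11 and 12 to move the double bond.
- Also in its favour: ring closure and the C7 stereocentre come in one operation, whereas the chosen key step creates no stereocentre. C6 arrives as a protected diol that gives the aldehyde in two steps, which equals steps 15 and 16.
- Against it: C7 would be set by facial selectivity of hydroboration on an acyclic enol ether, guided only by the adjacent dioxolane centre and the remote C13. No ring enforces the 2,8-cis relationship, whereas the chosen plan sets C7 by an auxiliary.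
- Against it: the β-alkoxyalkylborane can eliminate, and an sp3–sp2 coupling that closes an eight-membered ring competes with intermolecular coupling, protodeboronation and β-hydride elimination.
- Against it: A1 requires methylenation of an ester in the presence of the iodoalkene.
- Comparison: the step count is comparable and the route is more convergent, but two uncertain selectivities are concentrated in one step.

Alternative 2: The cut is C11–C12, and C9–O is broken in the forward direction. The ketene acetal A3 is a 2-methylene-1,3-dioxane with a 1-chlorovinyl group on the C9 carbon. It would undergo a [3,3] Claisen rearrangement that enlarges the six-membered ring by two atoms to the eight-membered lactone A4.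

- In its favour: the rearrangement is concerted and strongly driven by formation of the lactone carbonyl. The cyclic transition state gives the cis ring alkene, and chlorine sits on C10 from the start, so no regiochemical correction is needed. On this point it is better than the chosen plan.
- Equal point: the medium ring is made by ring expansion and not by end-to-end closure, as in the chosen key step.
- Against it: A4 lacks the C12 oxygen and the ethyl group, and C13 is a lactone carbonyl.
- Against it: the lactone enolate would have to be hydroxylated at C12, and the carbonyl converted into a CH(Et) centre cis to C7. Both are substrate-controlled events on a flexible eight-membered ring, and the second needs carbonyl alkylidenation or addition–reduction chemistry next to a vinyl chloride.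
- Comparison: the key step itself is mechanistically cleaner, but the route is longer after it and the ring stereocentres are set late. The chosen plan sets C12 and C13 in step 1 under reagent control.

Alternative 3: The cut is C12–C13. The aldehyde A5 carries a γ-alkoxyallylstannane on the C7 oxygen. With BF3·OEt2 the oxygen-bearing allyl carbon would add to the C12 aldehyde in an intramolecular SE2′ reaction to give the hydroxy vinyl oxocene A6.

- In its favour: the ring and two stereocentres (C12, C13) form in one step, which is more than the chosen key step delivers. The chloroalkene is already in place (equal or better), and the cis alkene and the ether oxygen in the tether assist medium-ring closure.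
- Against it: in A6 the C12 hydroxyl is trans to the C13 substituent, which is the configuration of the bromide in 36. An invertive bromination would give the C12 epimer, so the carbinol must first be inverted, costing about two further steps.
- Against it: the vinyl group at C13 must be reduced to ethyl without touching the chloroalkene.
- Against it: A5 is a β,γ-unsaturated aldehyde with chlorine on the β-carbon and is prone to enolisation and conjugation.
- Against it: the 2,8-cis relationship depends on the conformation of an eight-membered transition state, and stoichiometric tin is involved.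
- Comparison: the bond-forming power of the key step is higher, but the stereochemical corrections cancel the gain in steps, and the risk sits in one late, non-correctable step.

Key step: step 10

Remark on the chemistry: the isopinocampheylboron reagents are assumed to follow their usual facial preference (reagent from (+)-α-pinene attacks the Si face of an aldehyde, reagent from (−)-α-pinene the Re face); locants C1–C15 follow the linear chain of 36.

## Steps

Step 1
Reactants: 1 allyl methoxymethyl ether; 2 propanal
Product: 4 (3R,4R)-4-(methoxymethoxy)hex-5-en-3-ol, via allylborane 3 (not isolated)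
Conditions: 1, s-BuLi, THF, −78 °C; (−)-Ipc2BOMe; BF3·OEt2; 2, −78 °C; then NaOH, H2O2
Reagents that add atoms: none
Why: Brown-type (Z)-γ-alkoxyallylboration: the lithiated ether is Z by chelation, and the derived borane 3 adds through a closed chair transition state that converts Z geometry into the syn C12/C13 relationship. The isopinocampheyl groups from (+)-α-pinene direct attack to the Si face of 2, which should give the (3R,4R) isomer.

Step 2
Reactants: 4 (3R,4R)-4-(methoxymethoxy)hex-5-en-3-ol; 5 bromoacetic acid
Product: 6 2-{[(3R,4R)-4-(methoxymethoxy)hex-5-en-3-yl]oxy}acetic acid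
Conditions: NaH, THF, 0 °C → rt; then aq. HCl to pH 3
Reagents that add atoms: none
Why: Williamson etherification: the secondary alkoxide displaces bromide from sodium bromoacetate. No stereocentre is involved and the MOM ether tolerates the brief, mildly acidic work-up.

Step 3
Reactants: 6 2-{[(3R,4R)-4-(methoxymethoxy)hex-5-en-3-yl]oxy}acetic acid; 7 (S)-4-benzyloxazolidin-2-one
Product: 9 (S)-4-benzyl-3-(2-{[(3R,4R)-4-(methoxymethoxy)hex-5-en-3-yl]oxy}acetyl)oxazolidin-2-one, via mixed anhydride 8 (not isolated)
Conditions: 6, t-BuCOCl, Et3N, THF, −78 → 0 °C; then 7, n-BuLi, THF, −78 → 0 °C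
Reagents that add atoms: none
Why: N-acylation of the lithiated oxazolidinone by the mixed pivalic anhydride 8. Attack goes to the less hindered glycolyl carbonyl.

Step 4
Reactants: 9 (S)-4-benzyl-3-(2-{[(3R,4R)-4-(methoxymethoxy)hex-5-en-3-yl]oxy}acetyl)oxazolidin-2-one; 10 propargyl bromide
Product: 12 (S)-4-benzyl-3-[(2R)-2-{[(3R,4R)-4-(methoxymethoxy)hex-5-en-3-yl]oxy}pent-4-ynoyl]oxazolidin-2-one, via sodium enolate 11 (not isolated)
Conditions: NaN(SiMe3)2, THF, −78 °C; 10, −78 → −45 °C
Reagents that add atoms: none
Why: Evans-type oxazolidinone glycolate alkylation: the chelated (Z)-sodium enolate 11 is alkylated by the reactive propargylic bromide on the face opposite the benzyl group (SN2, auxiliary control). This should set C7 as R irrespective of the existing C12/C13 centres.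

Step 5
Reactants: 12 (S)-4-benzyl-3-[(2R)-2-{[(3R,4R)-4-(methoxymethoxy)hex-5-en-3-yl]oxy}pent-4-ynoyl]oxazolidin-2-one
Product: 13 (2R)-2-{[(3R,4R)-4-(methoxymethoxy)hex-5-en-3-yl]oxy}pent-4-yn-1-ol
Conditions: NaBH4, THF/H2O, 0 °C → rt
Reagents that add atoms: none
Why: Hydride reduction of the exocyclic imide carbonyl releases the primary alcohol and the intact auxiliary. The alkyne, alkene and MOM ether are inert to NaBH4 and C7 is not enolised.

Step 6
Reactants: 13 (2R)-2-{[(3R,4R)-4-(methoxymethoxy)hex-5-en-3-yl]oxy}pent-4-yn-1-ol
Product: 14 tert-butyl{[(2R)-2-{[(3R,4R)-4-(methoxymethoxy)hex-5-en-3-yl]oxy}pent-4-yn-1-yl]oxy}diphenylsilane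
Conditions: TBDPSCl, imidazole, CH2Cl2, rt
Reagents that add atoms: tert-butyl(chloro)diphenylsilane, CC(C)(C)[Si](Cl)(c1ccccc1)c1ccccc1
Why: Standard silylation of a primary alcohol. This ether is chosen because it cannot ionise or cyclise onto the activated alkyne in step 7, has no benzylic C–H for carbene insertion in step 10, and survives the Lewis-acid MOM cleavage of step 13.

Step 7
Reactants: 14 tert-butyl{[(2R)-2-{[(3R,4R)-4-(methoxymethoxy)hex-5-en-3-yl]oxy}pent-4-yn-1-yl]oxy}diphenylsilane
Product: 15 (4R)-5-[(tert-butyldiphenylsilyl)oxy]-4-{[(3R,4R)-4-(methoxymethoxy)hex-5-en-3-yl]oxy}pentan-2-one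
Conditions: Ph3PAuNTf2 (2 mol %), H2O, 1,4-dioxane, 60 °C
Reagents that add atoms: water, O
Why: Markovnikov hydration of a terminal alkyne catalysed by cationic monovalent gold gives the methyl ketone. The soft π-acid does not activate the alkene, and the neutral medium spares the acetal and the silyl ether.

Step 8
Reactants: 15 (4R)-5-[(tert-butyldiphenylsilyl)oxy]-4-{[(3R,4R)-4-(methoxymethoxy)hex-5-en-3-yl]oxy}pentan-2-one
Product: 17 tert-butyl{[(2R)-4-[(tert-butyldimethylsilyl)oxy]-2-{[(3R,4R)-4-(methoxymethoxy)hex-5-en-3-yl]oxy}pent-4-en-1-yl]oxy}diphenylsilane, via lithium enolate 16 (not isolated)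
Conditions: LiN(i-Pr)2, THF, −78 °C (ketone added to base); TBSOTf, −78 °C; Et3N, aq. NaHCO3
Reagents that add atoms: tert-butyldimethylsilyl trifluoromethanesulfonate, CC(C)(C)[Si](C)(C)OS(=O)(=O)C(F)(F)F
Why: Kinetic enolisation with a hindered amide base at low temperature removes a methyl proton, and immediate O-silylation fixes the terminal enol ether. Enolisation toward C8, which would expel the C7 alkoxide, is avoided by inverse addition and fast trapping.

Step 9
Reactants: 17 tert-butyl{[(2R)-4-[(tert-butyldimethylsilyl)oxy]-2-{[(3R,4R)-4-(methoxymethoxy)hex-5-en-3-yl]oxy}pent-4-en-1-yl]oxy}diphenylsilane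
Product: 18 tert-butyl{[(2R,6R,7R)-4-[(tert-butyldimethylsilyl)oxy]-7-ethyl-6-(methoxymethoxy)-2,3,6,7-tetrahydrooxepin-2-yl]methoxy}diphenylsilane
Conditions: second-generation Grubbs catalyst (H2IMes)(PCy3)Cl2Ru=CHPh (5 mol %), PhH, 65 °C
Reagents that add atoms: none
Why: Ring-closing metathesis of a silyl enol ether diene: the catalyst initiates at the monosubstituted C11 vinyl group and closes onto the 1,1-disubstituted enol ether with loss of ethene. A seven-membered ring with an ether oxygen in the tether forms readily, and all three ring substituents are already in place (all cis).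

Step 10
Reactants: 18 tert-butyl{[(2R,6R,7R)-4-[(tert-butyldimethylsilyl)oxy]-7-ethyl-6-(methoxymethoxy)-2,3,6,7-tetrahydrooxepin-2-yl]methoxy}diphenylsilane; 19 chloroform
Product: 21 (2R,7R,8R,5E)-2-{[(tert-butyldiphenylsilyl)oxy]methyl}-5-chloro-8-ethyl-7-(methoxymethoxy)-2,3,7,8-tetrahydro-4H-oxocin-4-one (cis ring alkene), via dichlorocyclopropane 20 (not isolated)
Conditions: 19, KOt-Bu, pentane, −30 → 0 °C; filter through Celite, evaporate; PhMe, 90 °C
Reagents that add atoms: none
Why: KOt-Bu deprotonates chloroform and the trichloromethyl anion loses chloride to give singlet dichlorocarbene, which adds in a concerted electrophilic [2+1] step to the electron-rich C9=C11 enol ether of 18 to give the siloxy-dichlorocyclopropane 20. After the base is removed, warming in toluene ionises the chloride that is cis to the ring bonds while the C9–C11 bond opens in a disrotatory two-electron electrocyclic process pushed by the siloxy oxygen lone pair; the silyloxocarbenium ion then gives up its silyl group to chloride, leaving the 2-chloroenone 21 with C9–C10 and C10–C11 as the new skeletal bonds. The closest known reaction is the dihalocarbene ring expansion of carbocyclic silyl enol ethers to 2-halocycloalk-2-enones, applied here to an oxacyclic member of the same substrate class. The eight-membered ring is not closed end to end but arises by one-carbon enlargement of the seven-membered ring, so the entropic and transannular costs of a direct medium-ring cyclisation are avoided. No stereocentre is created, and the two cyclopropane centres of 20 (either face of attack) are destroyed on opening. The required selectivities are chemoselectivity for the enol ether, secured because it is the only alkene and strongly nucleophilic; the site of insertion, fixed by the enol ether position set in steps 8 and 9; and inward rotation of the ring bonds, which follows from loss of the endo chloride and gives the cis enone. That geometry is of no later consequence because C10=C11 is reduced in step 11, and the base is kept away from 21 because it is a β-alkoxy ketone (ring oxygen on C7) that could open by E1cB elimination.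

Step 11
Reactants: 21 (2R,7R,8R,5E)-2-{[(tert-butyldiphenylsilyl)oxy]methyl}-5-chloro-8-ethyl-7-(methoxymethoxy)-2,3,7,8-tetrahydro-4H-oxocin-4-one
Product: 23 (2R,7R,8R)-2-{[(tert-butyldiphenylsilyl)oxy]methyl}-5-chloro-8-ethyl-7-(methoxymethoxy)-3,6,7,8-tetrahydro-2H-oxocin-4-yl trifluoromethanesulfonate (cis ring alkene), via lithium enolate 22 (not isolated)
Conditions: LiBH(sec-Bu)3, THF, −78 °C (21 added to hydride); PhNTf2, −78 → 0 °C
Reagents that add atoms: N-phenylbis(trifluoromethanesulfonimide), O=S(=O)(N(c1ccccc1)S(=O)(=O)C(F)(F)F)C(F)(F)F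
Why: Conjugate (1,4) hydride addition of the bulky borohydride to the enone, whose β-carbon C11 carries only hydrogen and a ring carbon, gives solely the C9–C10 enolate 22, which is trapped on oxygen as the enol triflate. C11 becomes CH2, no stereocentre is formed, and the alkene is now C9=C10 with chlorine on C10.

Step 12
Reactants: 23 (2R,7R,8R)-2-{[(tert-butyldiphenylsilyl)oxy]methyl}-5-chloro-8-ethyl-7-(methoxymethoxy)-3,6,7,8-tetrahydro-2H-oxocin-4-yl trifluoromethanesulfonate
Product: 24 tert-butyl{[(2R,7R,8R,4E)-5-chloro-8-ethyl-7-(methoxymethoxy)-3,6,7,8-tetrahydro-2H-oxocin-2-yl]methoxy}diphenylsilane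
Conditions: Pd(OAc)2 (5 mol %), PPh3, HCO2H, n-Bu3N, DMF, 60 °C
Reagents that add atoms: none
Why: Palladium-catalysed formate reduction of an enol triflate: zerovalent palladium inserts into the C9–OTf bond much faster than into the vinylic C–Cl bond, formate supplies hydride with loss of CO2, and reductive elimination gives C9–H. The ring alkene geometry is retained.

Step 13
Reactants: 24 tert-butyl{[(2R,7R,8R,4E)-5-chloro-8-ethyl-7-(methoxymethoxy)-3,6,7,8-tetrahydro-2H-oxocin-2-yl]methoxy}diphenylsilane
Product: 25 (2R,3R,8R,5E)-8-{[(tert-butyldiphenylsilyl)oxy]methyl}-5-chloro-2-ethyl-3,4,7,8-tetrahydro-2H-oxocin-3-ol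
Conditions: ZnBr2, n-PrSH, CH2Cl2, 0 °C
Reagents that add atoms: none
Why: Lewis acid/thiol cleavage of the formaldehyde acetal: ZnBr2 activates the MOM group and the thiol captures the oxocarbenium ion. The primary tert-butyldiphenylsilyl ether and the chloroalkene should be untouched in this brief, aprotic reaction.

Step 14
Reactants: 25 (2R,3R,8R,5E)-8-{[(tert-butyldiphenylsilyl)oxy]methyl}-5-chloro-2-ethyl-3,4,7,8-tetrahydro-2H-oxocin-3-ol
Product: 26 tert-butyl{[(2R,7S,8R,4E)-7-bromo-5-chloro-8-ethyl-3,6,7,8-tetrahydro-2H-oxocin-2-yl]methoxy}diphenylsilane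
Conditions: CBr4, P(n-Oct)3, PhMe, 70 °C
Reagents that add atoms: carbon tetrabromide, BrC(Br)(Br)Br
Why: Appel-type bromination: bromide displaces the alkoxyphosphonium group in an SN2 step with inversion, turning the C12 alcohol cis to ethyl into the (12S)-bromide trans to ethyl. The non-polar solvent and the trialkylphosphine are chosen to disfavour elimination and oxonium participation; C6 is still silylated, so no second hydroxyl competes.

Step 15
Reactants: 26 tert-butyl{[(2R,7S,8R,4E)-7-bromo-5-chloro-8-ethyl-3,6,7,8-tetrahydro-2H-oxocin-2-yl]methoxy}diphenylsilane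
Product: 27 [(2R,7S,8R,4E)-7-bromo-5-chloro-8-ethyl-3,6,7,8-tetrahydro-2H-oxocin-2-yl]methanol
Conditions: HF·pyridine, pyridine, THF, 0 °C → rt
Reagents that add atoms: none
Why: Fluoride cleavage of the Si–O bond in a weakly acidic medium, which avoids base-induced loss of HBr from the secondary bromide.

Step 16
Reactants: 27 [(2R,7S,8R,4E)-7-bromo-5-chloro-8-ethyl-3,6,7,8-tetrahydro-2H-oxocin-2-yl]methanol
Product: 28 (2R,7S,8R,4E)-7-bromo-5-chloro-8-ethyl-3,6,7,8-tetrahydro-2H-oxocine-2-carbaldehyde
Conditions: Dess–Martin periodinane, CH2Cl2, 0 °C → rt; used at once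
Reagents that add atoms: none
Why: Dess–Martin oxidation under neutral, non-enolising conditions gives the α-alkoxy aldehyde without epimerising C7.

Step 17
Reactants: 28 (2R,7S,8R,4E)-7-bromo-5-chloro-8-ethyl-3,6,7,8-tetrahydro-2H-oxocine-2-carbaldehyde; 29 allyl chloride
Product: 31 (1S,2S)-1-[(2R,7S,8R,4E)-7-bromo-5-chloro-8-ethyl-3,6,7,8-tetrahydro-2H-oxocin-2-yl]-2-chlorobut-3-en-1-ol, via chloroallylborane 30 (not isolated)
Conditions: 29, (+)-Ipc2BOMe, LiN(c-Hex)2, THF, −95 °C; BF3·OEt2; 28, −95 °C; then HOCH2CH2NH2
Reagents that add atoms: none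
Why: (Z)-γ-Chloroallylboration: α-chloroallyllithium is captured by the borinate, and the resulting (Z)-γ-chloroallylborane 30 adds through a chair transition state, so Z geometry gives the syn C5/C6 chlorohydrin. The isopinocampheyl groups from (−)-α-pinene direct the reagent to the Re face of the aldehyde to give (5S,6S); this reagent control must override the Felkin/Cornforth preference of the α-alkoxy aldehyde, and the amine work-up avoids the alkaline peroxide that could close the chlorohydrin.

Step 18
Reactants: 32 ethynyltriisopropylsilane; 33 (Z)-1-bromoprop-1-ene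
Product: 34 (Z)-triisopropyl(pent-3-en-1-yn-1-yl)silane
Conditions: Pd(PPh3)2Cl2 (2 mol %), CuI (4 mol %), i-Pr2NH, THF, rt
Reagents that add atoms: none
Why: Sonogashira coupling of a terminal alkyne with an alkenyl bromide, with retention of alkene geometry. The geometry of 34 is in any case lost in step 19.

Step 19
Reactants: 31 (1S,2S)-1-[(2R,7S,8R,4E)-7-bromo-5-chloro-8-ethyl-3,6,7,8-tetrahydro-2H-oxocin-2-yl]-2-chlorobut-3-en-1-ol; 34 (Z)-triisopropyl(pent-3-en-1-yn-1-yl)silane
Product: 35 (1S,2S,3Z)-1-[(2R,7S,8R,4E)-7-bromo-5-chloro-8-ethyl-3,6,7,8-tetrahydro-2H-oxocin-2-yl]-2-chloro-6-(triisopropylsilyl)hex-3-en-5-yn-1-ol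
Conditions: second-generation Grubbs catalyst (H2IMes)(PCy3)Cl2Ru=CHPh (10 mol %), 34 (excess), PhH, 70 °C
Reagents that add atoms: none
Why: Z-selective cross-metathesis of a terminal alkene with a conjugated silyl enyne, with loss of propene. The slim, linear alkynyl group tolerates the cis arrangement in the ruthenacyclobutane, so the (Z)-enyne is the expected major isomer; the trisubstituted chloroalkene is too hindered and electron-poor to react.

Step 20
Reactants: 35 (1S,2S,3Z)-1-[(2R,7S,8R,4E)-7-bromo-5-chloro-8-ethyl-3,6,7,8-tetrahydro-2H-oxocin-2-yl]-2-chloro-6-(triisopropylsilyl)hex-3-en-5-yn-1-ol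
Product: 36 (1S,2S,3Z)-1-[(2R,7S,8R,4E)-7-bromo-5-chloro-8-ethyl-3,6,7,8-tetrahydro-2H-oxocin-2-yl]-2-chlorohex-3-en-5-yn-1-ol
Conditions: Bu4NF, AcOH, THF, −20 → 0 °C
Reagents that add atoms: none
Why: Fluoride-induced protodesilylation of the alkynylsilane. Acetic acid buffering and low temperature are meant to prevent epoxide closure of the chlorohydrin and elimination of HBr.

## Compound list

1 | allyl methoxymethyl ether, 3-(methoxymethoxy)prop-1-ene | C=CCOCOC | starting material
2 | propanal | CCC=O | starting material
3 | (Z)-[3-(methoxymethoxy)prop-2-en-1-yl]bis(isopinocampheyl)borane, isopinocampheyl groups from (+)-α-pinene | COCO/C=C\CB([C@@H]1C[C@@H]2C[C@H]([C@H]1C)C2(C)C)[C@@H]1C[C@@H]2C[C@H]([C@H]1C)C2(C)C | intermediate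
4 | (3R,4R)-4-(methoxymethoxy)hex-5-en-3-ol | CC[C@@H](O)[C@H](OCOC)C=C | intermediate
5 | bromoacetic acid | OC(=O)CBr | starting material
6 | 2-{[(3R,4R)-4-(methoxymethoxy)hex-5-en-3-yl]oxy}acetic acid | CC[C@@H](OCC(=O)O)[C@H](OCOC)C=C | intermediate
7 | (S)-4-benzyloxazolidin-2-one | O=C1N[C@@H](Cc2ccccc2)CO1 | starting material
8 | mixed anhydride of 6 and pivalic acid | CC[C@@H](OCC(=O)OC(=O)C(C)(C)C)[C@H](OCOC)C=C | intermediate
9 | (S)-4-benzyl-3-(2-{[(3R,4R)-4-(methoxymethoxy)hex-5-en-3-yl]oxy}acetyl)oxazolidin-2-one | CC[C@@H](OCC(=O)N1[C@@H](Cc2ccccc2)COC1=O)[C@H](OCOC)C=C | intermediate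
10 | propargyl bromide, 3-bromoprop-1-yne | C#CCBr | starting material
11 | sodium (Z)-enolate of 9 | [Na+].[O-]/C(=C\O[C@H](CC)[C@H](OCOC)C=C)N1[C@@H](Cc2ccccc2)COC1=O | intermediate
12 | (S)-4-benzyl-3-[(2R)-2-{[(3R,4R)-4-(methoxymethoxy)hex-5-en-3-yl]oxy}pent-4-ynoyl]oxazolidin-2-one | C#CC[C@@H](O[C@H](CC)[C@H](OCOC)C=C)C(=O)N1[C@@H](Cc2ccccc2)COC1=O | intermediate
13 | (2R)-2-{[(3R,4R)-4-(methoxymethoxy)hex-5-en-3-yl]oxy}pent-4-yn-1-ol | C#CC[C@H](CO)O[C@H](CC)[C@H](OCOC)C=C | intermediate
14 | tert-butyl{[(2R)-2-{[(3R,4R)-4-(methoxymethoxy)hex-5-en-3-yl]oxy}pent-4-yn-1-yl]oxy}diphenylsilane | C#CC[C@H](CO[Si](c1ccccc1)(c1ccccc1)C(C)(C)C)O[C@H](CC)[C@H](OCOC)C=C | intermediate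
15 | (4R)-5-[(tert-butyldiphenylsilyl)oxy]-4-{[(3R,4R)-4-(methoxymethoxy)hex-5-en-3-yl]oxy}pentan-2-one | CC(=O)C[C@H](CO[Si](c1ccccc1)(c1ccccc1)C(C)(C)C)O[C@H](CC)[C@H](OCOC)C=C | intermediate
16 | lithium enolate of 15 on the methyl side (C9=CH2) | [Li+].[O-]C(=C)C[C@H](CO[Si](c1ccccc1)(c1ccccc1)C(C)(C)C)O[C@H](CC)[C@H](OCOC)C=C | intermediate
17 | tert-butyl{[(2R)-4-[(tert-butyldimethylsilyl)oxy]-2-{[(3R,4R)-4-(methoxymethoxy)hex-5-en-3-yl]oxy}pent-4-en-1-yl]oxy}diphenylsilane | C=C(O[Si](C)(C)C(C)(C)C)C[C@H](CO[Si](c1ccccc1)(c1ccccc1)C(C)(C)C)O[C@H](CC)[C@H](OCOC)C=C | intermediate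
18 | tert-butyl{[(2R,6R,7R)-4-[(tert-butyldimethylsilyl)oxy]-7-ethyl-6-(methoxymethoxy)-2,3,6,7-tetrahydrooxepin-2-yl]methoxy}diphenylsilane (all-cis oxepene silyl enol ether) | CC(C)(C)[Si](c1ccccc1)(c1ccccc1)OC[C@H]1CC(O[Si](C)(C)C(C)(C)C)=C[C@@H](OCOC)[C@@H](CC)O1 | intermediate
19 | chloroform | ClC(Cl)Cl | starting material
20 | tert-butyl{[(3R,5R,6R)-1-[(tert-butyldimethylsilyl)oxy]-8,8-dichloro-5-ethyl-6-(methoxymethoxy)-4-oxabicyclo[5.1.0]octan-3-yl]methoxy}diphenylsilane (both cis-fused cyclopropane diastereomers) | CC(C)(C)[Si](c1ccccc1)(c1ccccc1)OC[C@H]1CC2(O[Si](C)(C)C(C)(C)C)C(Cl)(Cl)C2[C@@H](OCOC)[C@@H](CC)O1 | intermediate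
21 | (2R,7R,8R,5E)-2-{[(tert-butyldiphenylsilyl)oxy]methyl}-5-chloro-8-ethyl-7-(methoxymethoxy)-2,3,7,8-tetrahydro-4H-oxocin-4-one (cis ring alkene) | CC(C)(C)[Si](c1ccccc1)(c1ccccc1)OC[C@H]1CC(=O)/C(Cl)=C\[C@@H](OCOC)[C@@H](CC)O1 | intermediate
22 | lithium enolate from 1,4-reduction of 21 (O− on C9, C9=C10 cis in the ring) | [Li+].CC(C)(C)[Si](c1ccccc1)(c1ccccc1)OC[C@H]1C/C([O-])=C(Cl)\C[C@@H](OCOC)[C@@H](CC)O1 | intermediate
23 | (2R,7R,8R)-2-{[(tert-butyldiphenylsilyl)oxy]methyl}-5-chloro-8-ethyl-7-(methoxymethoxy)-3,6,7,8-tetrahydro-2H-oxocin-4-yl trifluoromethanesulfonate (cis ring alkene) | CC(C)(C)[Si](c1ccccc1)(c1ccccc1)OC[C@H]1C/C(OS(=O)(=O)C(F)(F)F)=C(Cl)\C[C@@H](OCOC)[C@@H](CC)O1 | intermediate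
24 | tert-butyl{[(2R,7R,8R,4E)-5-chloro-8-ethyl-7-(methoxymethoxy)-3,6,7,8-tetrahydro-2H-oxocin-2-yl]methoxy}diphenylsilane | CC(C)(C)[Si](c1ccccc1)(c1ccccc1)OC[C@H]1C/C=C(/Cl)C[C@@H](OCOC)[C@@H](CC)O1 | intermediate
25 | (2R,3R,8R,5E)-8-{[(tert-butyldiphenylsilyl)oxy]methyl}-5-chloro-2-ethyl-3,4,7,8-tetrahydro-2H-oxocin-3-ol | CC(C)(C)[Si](c1ccccc1)(c1ccccc1)OC[C@H]1C/C=C(/Cl)C[C@@H](O)[C@@H](CC)O1 | intermediate
26 | tert-butyl{[(2R,7S,8R,4E)-7-bromo-5-chloro-8-ethyl-3,6,7,8-tetrahydro-2H-oxocin-2-yl]methoxy}diphenylsilane | CC(C)(C)[Si](c1ccccc1)(c1ccccc1)OC[C@H]1C/C=C(/Cl)C[C@H](Br)[C@@H](CC)O1 | intermediate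
27 | [(2R,7S,8R,4E)-7-bromo-5-chloro-8-ethyl-3,6,7,8-tetrahydro-2H-oxocin-2-yl]methanol | OC[C@H]1C/C=C(/Cl)C[C@H](Br)[C@@H](CC)O1 | intermediate
28 | (2R,7S,8R,4E)-7-bromo-5-chloro-8-ethyl-3,6,7,8-tetrahydro-2H-oxocine-2-carbaldehyde | O=C[C@H]1C/C=C(/Cl)C[C@H](Br)[C@@H](CC)O1 | intermediate
29 | allyl chloride, 3-chloroprop-1-ene | C=CCCl | starting material
30 | (Z)-(3-chloroprop-2-en-1-yl)bis(isopinocampheyl)borane, isopinocampheyl groups from (−)-α-pinene | Cl/C=C\CB([C@H]1C[C@H]2C[C@@H]([C@@H]1C)C2(C)C)[C@H]1C[C@H]2C[C@@H]([C@@H]1C)C2(C)C | intermediate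
31 | (1S,2S)-1-[(2R,7S,8R,4E)-7-bromo-5-chloro-8-ethyl-3,6,7,8-tetrahydro-2H-oxocin-2-yl]-2-chlorobut-3-en-1-ol | C=C[C@H](Cl)[C@@H](O)[C@H]1C/C=C(/Cl)C[C@H](Br)[C@@H](CC)O1 | intermediate
32 | ethynyltriisopropylsilane | C#C[Si](C(C)C)(C(C)C)C(C)C | starting material
33 | (Z)-1-bromoprop-1-ene | C/C=C\Br | starting material
34 | (Z)-triisopropyl(pent-3-en-1-yn-1-yl)silane | C/C=C\C#C[Si](C(C)C)(C(C)C)C(C)C | intermediate
35 | (1S,2S,3Z)-1-[(2R,7S,8R,4E)-7-bromo-5-chloro-8-ethyl-3,6,7,8-tetrahydro-2H-oxocin-2-yl]-2-chloro-6-(triisopropylsilyl)hex-3-en-5-yn-1-ol | CC(C)[Si](C#C/C=C\[C@H](Cl)[C@@H](O)[C@H]1C/C=C(/Cl)C[C@H](Br)[C@@H](CC)O1)(C(C)C)C(C)C | intermediate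
36 | (1S,2S,3Z)-1-[(2R,7S,8R,4E)-7-bromo-5-chloro-8-ethyl-3,6,7,8-tetrahydro-2H-oxocin-2-yl]-2-chlorohex-3-en-5-yn-1-ol | C#C/C=C\[C@H](Cl)[C@@H](O)[C@H]1C/C=C(/Cl)C[C@H](Br)[C@@H](CC)O1 | target

## Step count and least certain steps

Total: 20 steps. Longest linear sequence: 19 steps (steps 1–17, 19 and 20); step 18 is a one-step branch.

Step 10 (key step). The most likely failures are three:
- loss of the silyl enol ether to the alkoxide base before the carbene adds;
- a sluggish opening, because a tert-butyldimethylsilyl group leaves less readily than a trimethylsilyl group;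
- ring opening of the product by E1cB loss of the C7 ether oxygen if base is still present when the β-alkoxy ketone forms.

Fallback, from 18 back to 21: cyclopropanation of 18 with Et2Zn and CH2I2 would give the siloxycyclopropane F1. Oxidative opening of its internal C9–C11 bond with FeCl3 in DMF would give the ring-enlarged β-chloro ketone F2. Elimination of HCl with NaOAc in methanol would give the eight-membered enone F3. α-Chlorination of F3 with PhSeCl and pyridine would then return to 21. This builds the same two bonds with a CH2 unit under non-basic ring-opening conditions and adds the chlorine afterwards.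

Step 11. The cis enone in an eight-membered ring is twisted and carries an α-chlorine, so 1,2-hydride addition may compete with 1,4-addition. Proton exchange between enolate 22 and unreacted 21 could also generate the C8 enolate, which would lose the ring oxygen. Fallback, from 21 back to 24: condensation of 21 with tosylhydrazine would give the tosylhydrazone F4. Reduction with catecholborane followed by NaOAc·3H2O and heat would give 24 directly, by 1,2-hydride addition to C=N, loss of sulfinate to the allylic diazene, and a 1,5-hydrogen shift with loss of N2. This approach profits from 1,2-reactivity instead of fighting it and bypasses 23.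

Step 17. Poor facial selectivity is the main risk, because the reagent must act against the Felkin/Cornforth preference of the α-alkoxy aldehyde; that preference is expected to be pronounced for a (Z)-γ-substituted allylborane. Epimerisation at C7 of the aldehyde and epoxide closure during work-up are lesser risks. Fallback, from 28 back to 31:
- a syn aldol of 28 with the dibutylboron enolate of (R)-4-benzyl-3-(chloroacetyl)oxazolidin-2-one (Bu2BOTf, Et3N, CH2Cl2, −78 → 0 °C), under strong auxiliary control, would give the α-chloro-β-hydroxy imide F5;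
- LiBH4 would remove the auxiliary to give the chloro diol F6;
- selective oxidation of the primary alcohol (TEMPO, PhI(OAc)2) would give the α-chloro-β-hydroxy aldehyde F7;
- non-basic methylenation (Zn, CH2Br2, TiCl4) would then give 31.

Step 14. Displacement at a hindered ring carbon flanked by the ether-bearing C13 is slow. Elimination toward C11 or C13, and participation of the ring oxygen with retention or ring contraction, can overtake the SN2 pathway. Fallback, from 25 back to 26: 25 would be converted with ClCH2SO2Cl and pyridine into the chloromethanesulfonate F8. This isolable, highly reactive sulfonate would then be displaced by Bu4NBr in toluene with inversion to give 26, separating activation from displacement.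

## Further compounds

F1 | step 10 | tert-butyl{[(3R,5R,6R)-1-[(tert-butyldimethylsilyl)oxy]-5-ethyl-6-(methoxymethoxy)-4-oxabicyclo[5.1.0]octan-3-yl]methoxy}diphenylsilane (cyclopropane diastereomers) | CC(C)(C)[Si](c1ccccc1)(c1ccccc1)OC[C@H]1CC2(O[Si](C)(C)C(C)(C)C)CC2[C@@H](OCOC)[C@@H](CC)O1
F2 | step 10 | (2R,7S,8R)-2-{[(tert-butyldiphenylsilyl)oxy]methyl}-6-chloro-8-ethyl-7-(methoxymethoxy)oxocan-4-one (C11 epimers) | CC(C)(C)[Si](c1ccccc1)(c1ccccc1)OC[C@H]1CC(=O)CC(Cl)[C@@H](OCOC)[C@@H](CC)O1
F3 | step 10 | (2R,7R,8R,5Z)-2-{[(tert-butyldiphenylsilyl)oxy]methyl}-8-ethyl-7-(methoxymethoxy)-2,3,7,8-tetrahydro-4H-oxocin-4-one | CC(C)(C)[Si](c1ccccc1)(c1ccccc1)OC[C@H]1CC(=O)/C=C\[C@@H](OCOC)[C@@H](CC)O1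
F4 | step 11 | p-toluenesulfonylhydrazone of 21 at C9 | CC(C)(C)[Si](c1ccccc1)(c1ccccc1)OC[C@H]1CC(=NNS(=O)(=O)c2ccc(C)cc2)/C(Cl)=C\[C@@H](OCOC)[C@@H](CC)O1
F5 | step 17 | (R)-4-benzyl-3-{(2R,3S)-3-[(2R,7S,8R,4E)-7-bromo-5-chloro-8-ethyl-3,6,7,8-tetrahydro-2H-oxocin-2-yl]-2-chloro-3-hydroxypropanoyl}oxazolidin-2-one | O=C1OC[C@@H](Cc2ccccc2)N1C(=O)[C@H](Cl)[C@@H](O)[C@H]1C/C=C(/Cl)C[C@H](Br)[C@@H](CC)O1
F6 | step 17 | (1S,2S)-1-[(2R,7S,8R,4E)-7-bromo-5-chloro-8-ethyl-3,6,7,8-tetrahydro-2H-oxocin-2-yl]-2-chloropropane-1,3-diol | OC[C@H](Cl)[C@@H](O)[C@H]1C/C=C(/Cl)C[C@H](Br)[C@@H](CC)O1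
F7 | step 17 | (2R,3S)-3-[(2R,7S,8R,4E)-7-bromo-5-chloro-8-ethyl-3,6,7,8-tetrahydro-2H-oxocin-2-yl]-2-chloro-3-hydroxypropanal | O=C[C@H](Cl)[C@@H](O)[C@H]1C/C=C(/Cl)C[C@H](Br)[C@@H](CC)O1
F8 | step 14 | (2R,3R,8R,5E)-8-{[(tert-butyldiphenylsilyl)oxy]methyl}-5-chloro-2-ethyl-3,4,7,8-tetrahydro-2H-oxocin-3-yl chloromethanesulfonate | CC(C)(C)[Si](c1ccccc1)(c1ccccc1)OC[C@H]1C/C=C(/Cl)C[C@@H](OS(=O)(=O)CCl)[C@@H](CC)O1
A1 | alternative 1 | (4S)-4-(1-{[(3R,4R,6E)-6-chloro-7-iodo-4-(methoxymethoxy)hept-6-en-3-yl]oxy}vinyl)-2,2-dimethyl-1,3-dioxolane | CC[C@@H](OC(=C)[C@@H]1COC(C)(C)O1)[C@H](OCOC)C/C(Cl)=C\I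
A2 | alternative 1 | (4S)-4-[(2R,7R,8R,4E)-5-chloro-8-ethyl-7-(methoxymethoxy)-3,6,7,8-tetrahydro-2H-oxocin-2-yl]-2,2-dimethyl-1,3-dioxolane | CC1(C)OC[C@H](O1)[C@H]2C/C=C(/Cl)C[C@@H](OCOC)[C@@H](CC)O2
A3 | alternative 2 | (6R)-6-[(benzyloxy)methyl]-4-(1-chlorovinyl)-2-methylene-1,3-dioxane (either epimer at the chlorovinyl-bearing carbon) | C=C1O[C@@H](COCc2ccccc2)CC(C(Cl)=C)O1
A4 | alternative 2 | (8R,5E)-8-[(benzyloxy)methyl]-5-chloro-3,4,7,8-tetrahydro-2H-oxocin-2-one (cis ring alkene) | c1ccccc1COC[C@H]1C/C=C(/Cl)CCC(=O)O1
A5 | alternative 3 | (6R,3E)-3-chloro-7-[(4-methoxybenzyl)oxy]-6-{[(Z)-3-(tributylstannyl)prop-1-en-1-yl]oxy}hept-3-enal | COc1ccc(COC[C@@H](C/C=C(/Cl)CC=O)O/C=C\C[Sn](CCCC)(CCCC)CCCC)cc1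
A6 | alternative 3 | (2R,3S,8R,5E)-5-chloro-8-{[(4-methoxybenzyl)oxy]methyl}-2-vinyl-3,4,7,8-tetrahydro-2H-oxocin-3-ol | COc1ccc(COC[C@H]2C/C=C(/Cl)C[C@H](O)[C@@H](C=C)O2)cc1
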